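## Structural features

Numbering used throughout (drimane type): ring A = C1–C2–C3–C4–C5–C10, ring B = C5–C6–C7–C8–C9–C10, and C11 is the methylene between C9 and the quinone; β is the face of ring B that carries C11, α the opposite face. The target is a 2-hydroxy-5-methoxy-1,4-benzoquinone alkylated at its C3 by C11, which hangs on the quaternary carbon C9 of a trans-fused decalin. Ring A carries the gem-dimethyl carbon C4 next to the ring-fusion carbinol C5. Four contiguous stereocentres lie in ring B: C5 (tertiary OH), C10 (H), C9 (CH3 and C11) and C8 (CH3). In the given (5R,8S,9S,10S) isomer the C5 hydroxyl, C11 and the C8 methyl are β and H10 and the C9 methyl are α, so C11 is axial and 1,3-syn-diaxial to the C5–O bond. This is the C9-epimeric arrangement to the one expected from an alkylation anti to the C5 oxygen or from a stereospecific 1,2-shift cascade of a drimane, so the real difficulty is the quaternary centre C9 in its relation to C5, C8 and C10; C11 is neopentyl, so the C11–aryl bond cannot come from a substitution at C11. Fragile groups are the tertiary alcohol flanked by the quaternary C4 (ionization, dehydration, Wagner–Meerwein shift) and the hydroxyquinone (reduction, nucleophiles, base), which also lies within reach of the C5 hydroxyl. The key step exploits two facts: ring B with a C5=C6 alkene and a carboxyl-level C11 on C9 is the retron of a lactone-enolate Claisen ring contraction (C9–C10 formed, C6–O broken), and the syn-diaxial C11/C5–O pair lets the C11 carboxyl itself deliver the C5 oxygen through a temporary γ-lactone.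

## Logic of the disconnections

20 ⇒ 19 ⇒ 18. Cut: the O–H/O–CH3 exchange at the quinone carbon next to the side chain, then the two quinone C=O bonds back to aryl C–OCH3. The quinone is the most fragile part and is carried as a tetramethoxyarene that tolerates organolithium and dissolving-metal chemistry. The gain is a locally symmetric aryl group, so no regiochemistry arises in making it. The forward steps must stop the oxidation at the dimethoxy-para-quinone and hydrolyse only the methoxy group next to the side chain.

18 ⇒ 17 ⇒ 14 + 15 (through 16). Cut: the C11–aryl bond. C11 is neopentyl, so the bond is made by carbonyl addition to C11 at the aldehyde level, and the extra benzylic oxygen is removed afterwards. The gain is a split into the commercial symmetric arene 15 and a terpenoid half 14. The demand is addition of a hindered aryllithium to a masked neopentyl aldehyde, and deoxygenation at C11 without touching the C5 hydroxyl.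

14 ⇒ 13 ⇒ 12 ⇒ 11. Cut: the C5–O bond; the C11–O bond of the lactone is a temporary bond that is not in the target. Because the C5 oxygen is syn-diaxial to C11, it is delivered intramolecularly by the C11 carboxyl. The gain is that C5 and the ring-fusion question disappear, leaving a Δ5-octalin acid with three stereocentres. The demand is that the carboxyl becomes axial on ring B and attacks the tertiary C5, and that the auxiliary iodine at C6 is removed without rearrangement.

11 ⇒ 8 (through 10 and 9), the key disconnection. Cut: the C9–C10 bond of ring B and the C8–CH3 bond; reconnect C6–O. The γ,δ-unsaturated acid C11–C9–C10–C5=C6 is a Claisen retron. Tying C11 and C6–O into a six-membered lactone turns the rearrangement into a ring contraction with one possible (boat) transition state, and the enoate form of that lactone lets the C8 methyl enter by conjugate addition anti to C6. The gain is that ring B, the quaternary C9, C10 and C8 collapse to one carbinol stereocentre (C6) in a monocyclic lactone that carries ring A as an alkenyl substituent. The demand is trans conjugate addition and a [3,3] shift through a boat despite the quaternary C4 on the central allyl carbon.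

8 ⇒ 7 ⇒ 6. Cut: the C8=C9 alkene (metathesis) and the ester C11–O bond. This is the standard access to 6-substituted 5,6-dihydropyran-2-ones and leads back to a homoallylic alcohol. The demand is ring closure to a trisubstituted enoate without touching the ring-A alkene.

6 ⇒ 4. Cut: the C6–C7 bond. Asymmetric allylboration sets C6, the only reagent-controlled stereocentre; C8, C9, C10 and C5 are all relayed from it and C6 itself ends as a methylene group. The demand is high facial selectivity on a hindered enal.

4 ⇒ 2 ⇒ 1. Cut: the C5–CHO bond. A vinyl anion from the ketone brings in ring A with its gem-dimethyl carbon from commercial 1. The demand is regiospecific vinyllithium formation, which is secured because 1 has a single α-methylene group.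

## Other disconnections considered

Alternative 1: (the first that comes to mind) cut C9–C11 and alkylate a ring-B ketone. The lithium enolate of the trans-fused 5-silyloxy-9-methyl-8-decalone A1 would be C-benzylated with 2,3,5,6-tetramethoxybenzyl bromide A2 to give A3, and the C8 methyl would follow by methylenation and hydrogenation. In the trans-decalin enolate the axial trajectory to the β face of C9 is 1,3-diaxial to the C5 oxygen substituent, so the electrophile should enter from the α face, which is the opposite of the C9 configuration needed in A3. The C8 methyl would then come from hydrogenation next to a quaternary centre with no clear facial bias. Two of the four stereocentres would be uncontrolled or wrong, whereas the chosen plan makes the C5–O bond from C11 and so cannot give the wrong relation.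

Alternative 2: cut C5–C10 and C8–C9 in an intramolecular Diels–Alder reaction of the silyloxy-triene ester A4, closing both rings and all four stereocentres at once. For the C5 oxygen and the C8 methyl to end cis on ring B, the tether must occupy the inside position of the diene terminus C5 with the silyloxy group outside. A tether attached inside can reach the dienophile only when it is exo on the dienophile, and that transition state closes the cis-fused decalin with the C5 oxygen cis to H10. The diene with the tether outside would need both the silyloxy and the methyl group inside and should not reach the s-cis conformation. The trans ring fusion of the target is therefore geometrically excluded, however attractive the step count.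

Alternative 3: cut nothing in the skeleton and use a cationic 1,2-shift cascade. Ionization at C8 of the drimane A5 (H9 to C8, the C10 methyl to C9, H5 to C10, water to C5) would give A6. The shifts are suprafacial and anti, so the C9 methyl must end cis to the C8 methyl and the benzyl group trans to the incoming C5 hydroxyl. A6 is therefore the C9 epimer of 18, and no variation of conditions can change a stereospecific outcome. The C5 cation next to C4 would also be prone to a further methyl shift. The chosen plan avoids cations at C5 altogether.

Key step: step 6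

## Route

Remark: lactol 14 and carbinol 17 are expected as mixtures at C11 and their SMILES are left open at that carbon. This is inconsequential because C11 ends as a methylene group.

Step 1
Reactants: 1 2,2-dimethylcyclohexan-1-one
Product: 2 (E)-N'-(2,2-dimethylcyclohexylidene)-2,4,6-triisopropylbenzenesulfonohydrazide
Conditions: 2,4,6-triisopropylbenzenesulfonyl hydrazide, cat. HCl, MeOH, rt
Reagents that add atoms: 2,4,6-triisopropylbenzenesulfonyl hydrazide, NNS(=O)(=O)c1c(C(C)C)cc(C(C)C)cc1C(C)C
Why: Acid-catalysed hydrazone formation; the sulfonamide nitrogen should settle anti to the quaternary carbon, i.e. syn to the only α-methylene group, as the next step requires.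

Step 2
Reactants: 2 (E)-N'-(2,2-dimethylcyclohexylidene)-2,4,6-triisopropylbenzenesulfonohydrazide
Product: 4 6,6-dimethylcyclohex-1-ene-1-carbaldehyde, via 6,6-dimethylcyclohex-1-en-1-yllithium 3 (not isolated)
Conditions: n-BuLi (2.2 equiv), THF, −78 → 0 °C; DMF, −78 °C → rt; aq. NH4Cl
Reagents that add atoms: N,N-dimethylformamide, CN(C)C=O
Why: Shapiro reaction: double deprotonation, then loss of sulfinate and N2, gives the vinyllithium regiospecifically because C2 of the ketone is quaternary; formylation with DMF gives the enal.

Step 3
Reactants: 4 6,6-dimethylcyclohex-1-ene-1-carbaldehyde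
Product: 6 (1R)-1-(6,6-dimethylcyclohex-1-en-1-yl)but-3-en-1-ol, via diisopinocampheylborinate ester 5 (not isolated)
Conditions: (+)-Ipc2B(allyl) (from (−)-α-pinene), Et2O, −78 °C; then 3 M NaOH, 30% H2O2, 0 °C → rt
Reagents that add atoms: (+)-B-allyldiisopinocampheylborane, C=CCB([C@H]1C[C@H]2C[C@@H]([C@@H]1C)C2(C)C)[C@H]1C[C@H]2C[C@@H]([C@@H]1C)C2(C)C
Why: Brown asymmetric allylboration through a closed chair transition state; this reagent antipode should deliver allyl to the aldehyde face that gives the (R)-carbinol when the aldehyde substituent outranks allyl (as with benzaldehyde), setting C6, the only reagent-controlled stereocentre. The configuration would be confirmed by Mosher ester analysis before going on.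

Step 4
Reactants: 6 (1R)-1-(6,6-dimethylcyclohex-1-en-1-yl)but-3-en-1-ol
Product: 7 (1R)-1-(6,6-dimethylcyclohex-1-en-1-yl)but-3-en-1-yl 2-methylprop-2-enoate
Conditions: methacryloyl chloride, Et3N, DMAP (cat.), CH2Cl2, 0 °C → rt
Reagents that add atoms: methacryloyl chloride, CC(=C)C(Cl)=O
Why: Standard DMAP-catalysed acylation of a secondary alcohol; no stereocentre is touched.

Step 5
Reactants: 7 (1R)-1-(6,6-dimethylcyclohex-1-en-1-yl)but-3-en-1-yl 2-methylprop-2-enoate
Product: 8 (6R)-6-(6,6-dimethylcyclohex-1-en-1-yl)-3-methyl-5,6-dihydro-2H-pyran-2-one
Conditions: second-generation Grubbs catalyst RuCl2(=CHPh)(H2IMes)(PCy3) (5 mol %), toluene (0.01 M), 80 °C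
Reagents that add atoms: none
Why: Ring-closing metathesis between the terminal alkene and the methacrylate alkene gives the α-methyl-α,β-unsaturated δ-lactone with loss of ethene; the trisubstituted ring-A alkene next to a quaternary carbon should be inert to the ruthenium carbene.

Step 6
Reactants: 8 (6R)-6-(6,6-dimethylcyclohex-1-en-1-yl)-3-methyl-5,6-dihydro-2H-pyran-2-one
Product: 11 (1S,2S,8aR)-1,2,5,5-tetramethyl-1,2,3,5,6,7,8,8a-octahydronaphthalene-1-carboxylic acid, via cyclic trimethylsilyl ketene acetal 9 (not isolated), via trimethylsilyl ester 10 (not isolated)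
Conditions: Me2CuLi (1.3 equiv, from MeLi and CuI), TMSCl, THF, −78 °C; filter under argon, toluene, 105 °C; H2O, THF, dilute HCl to pH 3, rt
Reagents that add atoms: lithium dimethylcuprate, [Li+].C[Cu-]C; chlorotrimethylsilane, C[Si](C)(C)Cl (silicon carried only by 9 and 10)
Why: Me2CuLi activated by TMSCl adds its methyl group to C8 of 8 by axial attack on the half-chair lactone anti to the pseudo-equatorial C6 cyclohexenyl group, which sets C8 (S) and traps the enolate as the cyclic silyl ketene acetal 9 with a ring-fixed double-bond geometry. On heating, 9 undergoes a suprafacial [3,3]-sigmatropic shift over O–C6–C5=C10 and C9=C11 (Ireland–Claisen rearrangement of a lactone silyl ketene acetal, the known ring contraction of 6-alkenyl-tetrahydropyran-2-ones and 6-alkenyl-1,4-dioxan-2-ones): the C9–C10 bond forms, the C6–O bond breaks, and ring B is closed as a six-membered carbocycle carrying the C5=C6 alkene and the C11 silyl ester 10. Because C9 and C6 are also joined by the C8–C7 bridge, the six reacting atoms can only adopt a boat-like, bicyclo[2.2.2]octane-like transition state, so there is no chair alternative and the outcome is fixed by geometry. C10: the new bond is made on the face of the C5=C10 alkene from which the C6–O bond departs, so the C6 (R) centre is transferred to C10 and is itself erased. C9: the bridge and the lactone oxygen hold C10 over one face of the endocyclic ketene acetal, and in the boat H10 eclipses C8 and C1 eclipses the C9 methyl, which places C11 cis to C1 and trans to H10. C8/C9: because the C8 methyl is trans to the C6 substituent it points away from the incoming alkene and ends cis to C11 and trans to the C9 methyl. The selectivities needed are conjugate addition in preference to SN2′ attack on the allylic lactone C–O bond (secured by TMSCl activation at −78 °C and only a small excess of cuprate) and rearrangement in preference to decomposition of 9 (helped by the small trimethylsilyl group, which limits the eclipsing with the quaternary C4 on C5). Mild hydrolysis of 10 then gives 11 with C8, C9 and C10 as in the target.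

Step 7
Reactants: 11 (1S,2S,8aR)-1,2,5,5-tetramethyl-1,2,3,5,6,7,8,8a-octahydronaphthalene-1-carboxylic acid
Product: 12 6α-iodo-5β,11-γ-lactone (trans-decalin with 8β-methyl, 9α-methyl, 10α-H; the C11 carbonyl on C9 bridged through oxygen to C5; iodine on C6 trans to the lactone oxygen)
Conditions: I2, KI, NaHCO3, THF/H2O, 0 °C, dark
Reagents that add atoms: iodine, II
Why: Iodolactonization: the C9 carboxylate opens the iodonium ion at the tertiary C5 (Markovnikov, 5-exo) from its own β face with iodine anti on C6. Since the C5–O bond is delivered by C11 it must be cis to C11, and with the C9/C10 relation from step 6 it is trans to H10, i.e. the trans-decalin carbinol configuration of the target.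

Step 8
Reactants: 12 6α-iodo-5β,11-γ-lactone
Product: 13 5β,11-γ-lactone (trans-decalin with 4,4-dimethyl, 8β-methyl, 9α-methyl, 10α-H; C11 carbonyl on C9 bridged through oxygen to C5)
Conditions: Bu3SnH (0.3 M), AIBN (cat.), toluene, 80 °C
Reagents that add atoms: none
Why: Radical chain dehalogenation; C6 becomes a methylene group so no stereocentre is at stake, and the high stannane concentration should keep hydrogen transfer faster than a 1,2-acyloxy shift of the β-(acyloxy)alkyl radical.

Step 9
Reactants: 13 5β,11-γ-lactone
Product: 14 lactol (cyclic hemiacetal of the C11 aldehyde with the C5 hydroxyl, both C11 anomers)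
Conditions: i-Bu2AlH (1.1 equiv), CH2Cl2, −78 °C; aq. potassium sodium tartrate
Reagents that add atoms: none
Why: Low-temperature reduction of a hindered γ-lactone with i-Bu2AlH stops at the aluminium hemiacetal, released on work-up as the lactol, i.e. the masked C11 aldehyde.

Step 10
Reactants: 14 lactol; 15 1,2,4,5-tetramethoxybenzene
Product: 17 11-(2,3,5,6-tetramethoxyphenyl)-5β,11-diol (benzylic carbinol on C9, both C11 epimers; tertiary 5-OH free), via 2,3,5,6-tetramethoxyphenyllithium 16 (not isolated)
Conditions: 15 (3 equiv), n-BuLi, TMEDA, THF, 0 °C; then 14, 0 °C → rt; aq. NH4Cl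
Reagents that add atoms: none
Why: Directed ortho-lithiation of 15 (each ring hydrogen lies between two methoxy groups) gives 16; the first equivalent deprotonates the lactol, whose lithium alkoxide opens to the C11 aldehyde, and 1,2-addition forms the C11–aryl bond. C9 bears no hydrogen, so enolization cannot compete, and the new carbinol centre is removed in step 11.

Step 11
Reactants: 17 11-(2,3,5,6-tetramethoxyphenyl)-5β,11-diol
Product: 18 (1S,2S,4aR,8aS)-1,2,5,5-tetramethyl-1-[(2,3,5,6-tetramethoxyphenyl)methyl]octahydronaphthalen-4a(2H)-ol
Conditions: Li, liq. NH3/THF, −78 °C; then solid NH4Cl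
Reagents that add atoms: none
Why: Dissolving-metal (Birch-type) reductive cleavage of the benzylic C–O bond: electron transfer to the arene, loss of the benzylic oxygen and protonation; the non-benzylic tertiary C5–O bond should not be cleaved.

Step 12
Reactants: 18 (1S,2S,4aR,8aS)-1,2,5,5-tetramethyl-1-[(2,3,5,6-tetramethoxyphenyl)methyl]octahydronaphthalen-4a(2H)-ol
Product: 19 3-{[(1S,2S,4aR,8aS)-4a-hydroxy-1,2,5,5-tetramethyldecahydronaphthalen-1-yl]methyl}-2,5-dimethoxycyclohexa-2,5-diene-1,4-dione
Conditions: (NH4)2Ce(NO3)6 (2.5 equiv), MeCN/H2O, 0 °C
Reagents that add atoms: water, O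
Why: Oxidative demethylation of a para-dimethoxy pair through the arene radical cation and attack of water gives the para-quinone; either para pair leads to the same 3-alkyl-2,5-dimethoxyquinone because of the local symmetry of the aryl group.

Step 13
Reactants: 19 3-{[(1S,2S,4aR,8aS)-4a-hydroxy-1,2,5,5-tetramethyldecahydronaphthalen-1-yl]methyl}-2,5-dimethoxycyclohexa-2,5-diene-1,4-dione
Product: 20 2-hydroxy-3-{[(1S,2S,4aR,8aS)-4a-hydroxy-1,2,5,5-tetramethyldecahydronaphthalen-1-yl]methyl}-5-methoxycyclohexa-2,5-diene-1,4-dione (CNP0209468.2)
Conditions: KOH, MeOH/H2O, 0 °C → rt; then 1 M HCl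
Reagents that add atoms: potassium hydroxide, [K+].[OH-]
Why: Addition–elimination of hydroxide at the vinylogous ester carbon next to the side chain, whose methoxy group is twisted out of conjugation by the flanking carbonyl and the neopentyl substituent and should therefore be the more electrophilic. The hydroxyquinone formed is deprotonated, which shields the second methoxy group from further attack, and acidification releases 20.

## Compound list

1 | 2,2-dimethylcyclohexan-1-one | CC1(C)CCCCC1=O | starting material
2 | (E)-N'-(2,2-dimethylcyclohexylidene)-2,4,6-triisopropylbenzenesulfonohydrazide | CC1(C)CCCC/C1=N\NS(=O)(=O)c1c(C(C)C)cc(C(C)C)cc1C(C)C | intermediate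
3 | 6,6-dimethylcyclohex-1-en-1-yllithium (not isolated) | [Li]C1=CCCCC1(C)C | intermediate
4 | 6,6-dimethylcyclohex-1-ene-1-carbaldehyde | O=CC1=CCCCC1(C)C | intermediate
5 | (1R)-1-(6,6-dimethylcyclohex-1-en-1-yl)but-3-en-1-yl diisopinocampheylborinate (not isolated) | C=CC[C@@H](OB([C@H]1C[C@H]2C[C@@H]([C@@H]1C)C2(C)C)[C@H]1C[C@H]2C[C@@H]([C@@H]1C)C2(C)C)C1=CCCCC1(C)C | intermediate
6 | (1R)-1-(6,6-dimethylcyclohex-1-en-1-yl)but-3-en-1-ol | C=CC[C@@H](O)C1=CCCCC1(C)C | intermediate
7 | (1R)-1-(6,6-dimethylcyclohex-1-en-1-yl)but-3-en-1-yl 2-methylprop-2-enoate | C=CC[C@@H](OC(=O)C(C)=C)C1=CCCCC1(C)C | intermediate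
8 | (6R)-6-(6,6-dimethylcyclohex-1-en-1-yl)-3-methyl-5,6-dihydro-2H-pyran-2-one | CC1=CC[C@@H](OC1=O)C1=CCCCC1(C)C | intermediate
9 | {[(4S,6R)-6-(6,6-dimethylcyclohex-1-en-1-yl)-3,4-dimethyl-5,6-dihydro-4H-pyran-2-yl]oxy}trimethylsilane (not isolated) | C[C@H]1C[C@@H](OC(O[Si](C)(C)C)=C1C)C1=CCCCC1(C)C | intermediate
10 | trimethylsilyl (1S,2S,8aR)-1,2,5,5-tetramethyl-1,2,3,5,6,7,8,8a-octahydronaphthalene-1-carboxylate (not isolated) | C[Si](C)(C)OC(=O)[C@@]1(C)[C@@H](C)CC=C2[C@H]1CCCC2(C)C | intermediate
11 | (1S,2S,8aR)-1,2,5,5-tetramethyl-1,2,3,5,6,7,8,8a-octahydronaphthalene-1-carboxylic acid | OC(=O)[C@@]1(C)[C@@H](C)CC=C2[C@H]1CCCC2(C)C | intermediate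
12 | 6α-iodo-5β,11-γ-lactone of the trans-decalin (8β-methyl, 9α-methyl, 10α-H; iodine trans to the lactone oxygen) | O=C1[C@@]2(C)[C@@H](C)C[C@H](I)[C@@]3(O1)[C@H]2CCCC3(C)C | intermediate
13 | 5β,11-γ-lactone of the trans-decalin (4,4-dimethyl, 8β-methyl, 9α-methyl, 10α-H) | O=C1[C@@]2(C)[C@@H](C)CC[C@@]3(O1)[C@H]2CCCC3(C)C | intermediate
14 | lactol of 13 (cyclic hemiacetal at C11, both anomers) | OC1[C@@]2(C)[C@@H](C)CC[C@@]3(O1)[C@H]2CCCC3(C)C | intermediate
15 | 1,2,4,5-tetramethoxybenzene | COc1cc(OC)c(OC)cc1OC | starting material
16 | 2,3,5,6-tetramethoxyphenyllithium (not isolated) | [Li]c1c(OC)c(OC)cc(OC)c1OC | intermediate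
17 | 11-(2,3,5,6-tetramethoxyphenyl)-5β,11-diol (both C11 epimers) | COc1cc(OC)c(OC)c(c1OC)C(O)[C@@]1(C)[C@@H](C)CC[C@@]2(O)[C@H]1CCCC2(C)C | intermediate
18 | (1S,2S,4aR,8aS)-1,2,5,5-tetramethyl-1-[(2,3,5,6-tetramethoxyphenyl)methyl]octahydronaphthalen-4a(2H)-ol | COc1cc(OC)c(OC)c(c1OC)C[C@@]1(C)[C@@H](C)CC[C@@]2(O)[C@H]1CCCC2(C)C | intermediate
19 | 3-{[(1S,2S,4aR,8aS)-4a-hydroxy-1,2,5,5-tetramethyldecahydronaphthalen-1-yl]methyl}-2,5-dimethoxycyclohexa-2,5-diene-1,4-dione | COC1=CC(=O)C(OC)=C(C[C@@]2(C)[C@@H](C)CC[C@@]3(O)[C@H]2CCCC3(C)C)C1=O | intermediate
20 | 2-hydroxy-3-{[(1S,2S,4aR,8aS)-4a-hydroxy-1,2,5,5-tetramethyldecahydronaphthalen-1-yl]methyl}-5-methoxycyclohexa-2,5-diene-1,4-dione | COC1=CC(=O)C(O)=C(C[C@@]2(C)[C@@H](C)CC[C@@]3(O)[C@H]2CCCC3(C)C)C1=O | target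

## Step count and least certain steps

Total step count: 13. Longest linear sequence: 13 steps (1 → 20); 15 is used as purchased and enters in step 10.

Step 6 (key step). What may go wrong: the boat transition state may be raised by eclipsing between the quaternary C4 on C5 and the silyloxy group on C11, so that hydrolysis or silyl migration of 9 outruns the rearrangement. The cuprate may also attack the allylic lactone C–O bond in an SN2′ sense, and monovalent copper residues may degrade 9 on heating. Fallback (cycloaddition in place of the sigmatropic ring closure), setting out from 4 and coming back at 11: Wittig methylenation of 4 (Ph3P=CH2, THF) would give 6,6-dimethyl-1-vinylcyclohex-1-ene F1. A Diels–Alder reaction of F1 with commercial 3-methylfuran-2(5H)-one (Me2AlCl or 12 kbar, CH2Cl2) would give the racemic Diels–Alder lactone F2; the ring of the dienophile holds C11 and the C8 carbon branch cis, and the endo rule places the lactone carbonyl cis to C1. Opening of F2 at its O–CH2 carbon with PhSeNa (DMF, 120 °C) would give the racemic (phenylselanyl)methyl acid F3, and Bu3SnH/AIBN would reduce the C–Se bond to the C8 methyl group and give racemic 11. Separation on a chiral stationary phase would remove the enantiomeric acid ent-11 F4 and return 11.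

Step 13. What may go wrong: hydroxide may attack the unhindered methoxy-bearing carbon competitively, giving the regioisomeric hydroxyquinone, or the C5 alkoxide may add intramolecularly to the quinone before hydrolysis is complete. Fallback, setting out from 19 and coming back at 20: exhaustive hydrolysis (NaOH, aq. dioxane, 60 °C; then HCl) would give the 2,5-dihydroxyquinone F5. Acid-catalysed exchange in methanol (cat. TsOH, MeOH, rt) should then methylate only the vinylogous-acid hydroxyl remote from the side chain, giving 20.

Step 11. What may go wrong: over-reduction, i.e. Birch reduction of the electron-rich ring or reductive loss of a methoxy group, may compete with benzylic C–O cleavage. Fallback, setting out from 17 and coming back at 18: phenyl chlorothionoformate (pyridine, DMAP, CH2Cl2) should acylate only the secondary benzylic hydroxyl to give the O-phenyl thionocarbonate F6, and Bu3SnH/AIBN (toluene, 100 °C) would remove the oxygen by a radical chain (Barton–McCombie deoxygenation) to give 18.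

Step 10. What may go wrong: the lithium alkoxide of the bicyclic lactol may stay closed, so that no aldehyde is offered to the hindered aryllithium and 14 is recovered. Fallback, setting out from 13 and coming back at 17: 16 would be added to the lactone carbonyl of 13 itself (THF, 0 °C → rt), which should stop at the hydroxy aryl ketone F7 because a di-ortho-substituted aryl ketone next to a quaternary carbon resists a second addition; LiAlH4 (THF, reflux) would reduce F7 to 17.

Step 8. What may go wrong: the C6 radical may undergo a 1,2-acyloxy shift to the tertiary C5 radical, or the β-acyloxy iodide may eliminate back to 11. Fallback, setting out from 11 and coming back at 13 without passing through 12: direct Markovnikov hydrolactonization (cat. TfOH, CH2Cl2, 0 °C), in which the carboxyl traps the C5 cation as it forms; this fallback makes no new compound (F0).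

## Further compounds

F1 | step 6 | 6,6-dimethyl-1-vinylcyclohex-1-ene | C=CC1=CCCCC1(C)C
F2 | step 6 | racemic Diels–Alder lactone (C11 carbonyl on C9, O–CH2 on C8, C5=C6 alkene; enantiomer drawn leads to 11) | O=C1OC[C@H]2CC=C3[C@@H](CCCC3(C)C)[C@@]12C
F3 | step 6 | racemic 1,5,5-trimethyl-2-[(phenylselanyl)methyl]-1,2,3,5,6,7,8,8a-octahydronaphthalene-1-carboxylic acid (enantiomer drawn leads to 11) | OC(=O)[C@@]1(C)[C@@H](C[Se]c2ccccc2)CC=C2[C@H]1CCCC2(C)C
F4 | step 6 | (1R,2R,8aS)-1,2,5,5-tetramethyl-1,2,3,5,6,7,8,8a-octahydronaphthalene-1-carboxylic acid (ent-11) | OC(=O)[C@]1(C)[C@H](C)CC=C2[C@@H]1CCCC2(C)C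
F5 | step 13 | 2,5-dihydroxy-3-{[(1S,2S,4aR,8aS)-4a-hydroxy-1,2,5,5-tetramethyldecahydronaphthalen-1-yl]methyl}cyclohexa-2,5-diene-1,4-dione | OC1=CC(=O)C(O)=C(C[C@@]2(C)[C@@H](C)CC[C@@]3(O)[C@H]2CCCC3(C)C)C1=O
F6 | step 11 | O-phenyl thionocarbonate of 17 at the C11 hydroxyl | COc1cc(OC)c(OC)c(c1OC)C(OC(=S)Oc1ccccc1)[C@@]1(C)[C@@H](C)CC[C@@]2(O)[C@H]1CCCC2(C)C
F7 | step 10 | [(1S,2S,4aR,8aS)-4a-hydroxy-1,2,5,5-tetramethyldecahydronaphthalen-1-yl](2,3,5,6-tetramethoxyphenyl)methanone | COc1cc(OC)c(OC)c(c1OC)C(=O)[C@@]1(C)[C@@H](C)CC[C@@]2(O)[C@H]1CCCC2(C)C
F0 | step 8 | none | none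
A1 | alternative 1 | trans-fused 5β-(triethylsilyloxy)-4,4,9-trimethyl-8-decalone (10α-H) | C[C@@H]1C(=O)CC[C@@]2(O[Si](CC)(CC)CC)[C@H]1CCCC2(C)C
A2 | alternative 1 | 2,3,5,6-tetramethoxybenzyl bromide | COc1cc(OC)c(OC)c(CBr)c1OC
A3 | alternative 1 | 9β-(2,3,5,6-tetramethoxybenzyl)-9α-methyl-5β-(triethylsilyloxy)-8-decalone (configuration needed for the target) | COc1cc(OC)c(OC)c(c1OC)C[C@@]1(C)C(=O)CC[C@@]2(O[Si](CC)(CC)CC)[C@H]1CCCC2(C)C
A4 | alternative 2 | methyl (2Z,8E,10E)-8-[(tert-butyldimethylsilyl)oxy]-2,7,7-trimethyldodeca-2,8,10-trienoate | C/C=C/C=C(/O[Si](C)(C)C(C)(C)C)C(C)(C)CCC/C=C(/C)C(=O)OC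
A5 | alternative 3 | 11-(2,3,5,6-tetramethoxyphenyl)drim-8(12)-ene | C=C1CC[C@H]2C(C)(C)CCC[C@]2(C)[C@H]1Cc1c(OC)c(OC)cc(OC)c1OC
A6 | alternative 3 | C9 epimer of 18 (9β-methyl, 9α-benzyl) | COc1cc(OC)c(OC)c(c1OC)C[C@]1(C)[C@@H](C)CC[C@@]2(O)[C@H]1CCCC2(C)C
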